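The C2–C3–C4 bridge of ring C joins ring B (at C2) to ring A (at C4) and carries a heteroatom at each end: O1 on C2 and the carbonyl O on C4. This diaryl 1,3-dioxygenated C3 unit maps onto a 3,5-diarylisoxazole, with C2 as the C=N carbon and C4 as the C–O carbon.
Cuts: first O1–C2 of the pyranone, back to an o-hydroxyaryl enaminoketone (the N–O-opened isoxazole). Then C2–C3 and C4–O of the isoxazole, which leaves a ring B nitrile oxide and a ring A terminal arylacetylene.
Forward: rings A and B are bought as aromatic aldehydes. The ring A aldehyde is benzylated and homologated to the alkyne. Ring B gains its fourth oxygen (Baeyer–Villiger) and its formyl group (magnesium-directed ortho-formylation), and is then taken to the hydroximoyl chloride.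
The [3+2] cycloaddition joins the halves and closes the isoxazole. Hydrogenolysis opens it and frees all four phenols, and acid closes ring C last.
Stereochemistry: the target has no stereocentre and no stereogenic double bond. Only regiochemistry needs control, namely the ring B substitution pattern and the 3,5-orientation of the cycloaddition.
Key step: step 9

Remark: the aldoxime and its chloride are drawn in their usual E and Z forms. This geometry disappears in the nitrile oxide and has no bearing on the outcome.

Step 1
Reactants: 1 2,4,6-trihydroxybenzaldehyde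
Product: 2 2,4,6-tris(benzyloxy)benzaldehyde
Conditions: BnBr (3.6 equiv), K2CO3, DMF, 60 °C
Reagents that add atoms: benzyl bromide, BrCc1ccccc1
Why: Threefold Williamson etherification, in which the formyl group lowers the nucleophilicity of the ring carbons so that O-alkylation should prevail over C-benzylation, while warm DMF and excess base also bring the two hydrogen-bonded ortho hydroxyls to reaction.

Step 2
Reactants: 2 2,4,6-tris(benzyloxy)benzaldehyde; 3 dimethyl (1-diazo-2-oxopropyl)phosphonate (Ohira–Bestmann reagent)
Product: 4 1,3,5-tris(benzyloxy)-2-ethynylbenzene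
Conditions: 3 (1.5 equiv), K2CO3, MeOH/THF, 0 °C to rt
Reagents that add atoms: dimethyl (1-diazo-2-oxopropyl)phosphonate (compound 3), COP(=O)(OC)C(=[N+]=[N-])C(C)=O
Why: Seyferth–Gilbert homologation in its Ohira–Bestmann form, in which methanolysis of 3 frees the diazomethylphosphonate anion, olefination of the aldehyde followed by loss of N2 and a 1,2-hydrogen shift gives the terminal alkyne, and the mild base leaves the benzyl ethers alone (THF for solubility, excess reagent because the carbonyl is electron-rich and doubly ortho-substituted).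

Step 3
Reactants: 5 2-hydroxy-3,4-dimethoxybenzaldehyde
Product: 6 2-(benzyloxy)-3,4-dimethoxybenzaldehyde
Conditions: BnBr, K2CO3, DMF, 50 °C
Reagents that add atoms: benzyl bromide, BrCc1ccccc1
Why: Williamson etherification of the only free hydroxyl, which marks the oxygen destined to be the free 3'-OH with a group that hydrogenolysis removes at the end.

Step 4
Reactants: 6 2-(benzyloxy)-3,4-dimethoxybenzaldehyde
Product: 8 2-(benzyloxy)-3,4-dimethoxyphenol, via aryl formate 7 (not isolated)
Conditions: mCPBA, CH2Cl2, 0 °C to rt; aqueous work-up; then K2CO3 (cat.), MeOH, rt, under N2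
Reagents that add atoms: 3-chloroperoxybenzoic acid, O=C(OO)c1cccc(Cl)c1
Why: Baeyer–Villiger oxidation with a Dakin-type outcome, since the ortho and para alkoxy donors make the aryl group migrate to give formate 7, whose methanolysis delivers phenol 8 and so replaces the formyl carbon by the future 2'-oxygen at a fixed position.

Step 5
Reactants: 8 2-(benzyloxy)-3,4-dimethoxyphenol
Product: 9 3-(benzyloxy)-2-hydroxy-4,5-dimethoxybenzaldehyde
Conditions: MgCl2, Et3N, (CH2O)n, MeCN, reflux; 1 M HCl work-up
Reagents that add atoms: paraformaldehyde (reacts as formaldehyde), C=O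
Why: Magnesium-mediated ortho-formylation of a phenol (Casnati–Skattebøl reaction), in which the magnesium phenoxide passes formaldehyde through a chelate to an ortho carbon only, C6 is the single free ortho site (C2 bears OBn, the para carbon bears OMe), and a second formaldehyde oxidises the benzylic alkoxide to the aldehyde.

Step 6
Reactants: 9 3-(benzyloxy)-2-hydroxy-4,5-dimethoxybenzaldehyde
Product: 10 3-(benzyloxy)-2,4,5-trimethoxybenzaldehyde
Conditions: MeI, K2CO3, DMF, rt
Reagents that add atoms: iodomethane, CI
Why: Williamson methylation of the only acidic site completes the 2',4',5'-trimethoxy-3'-benzyloxy pattern of ring B.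

Step 7
Reactants: 10 3-(benzyloxy)-2,4,5-trimethoxybenzaldehyde
Product: 11 (E)-3-(benzyloxy)-2,4,5-trimethoxybenzaldehyde oxime
Conditions: NH2OH·HCl, NaOAc, EtOH/H2O, rt
Reagents that add atoms: hydroxylamine hydrochloride, Cl.NO
Why: Acetate-buffered condensation of an aromatic aldehyde with hydroxylamine (oxime formation), which touches neither the ethers nor the ring.

Step 8
Reactants: 11 (E)-3-(benzyloxy)-2,4,5-trimethoxybenzaldehyde oxime
Product: 12 (Z)-3-(benzyloxy)-N-hydroxy-2,4,5-trimethoxybenzenecarboximidoyl chloride
Conditions: NCS (1.0 equiv), DMF, rt; aqueous work-up, used crude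
Reagents that add atoms: N-chlorosuccinimide, O=C1CCC(=O)N1Cl
Why: Standard chlorination of an aldoxime to a hydroximoyl chloride, where exactly one equivalent of the mild chlorine donor in DMF should attack the oxime carbon faster than the one free ring position C6', which lies next to the electron-withdrawing C=N group.

Step 9
Reactants: 12 (Z)-3-(benzyloxy)-N-hydroxy-2,4,5-trimethoxybenzenecarboximidoyl chloride; 4 1,3,5-tris(benzyloxy)-2-ethynylbenzene
Product: 14 3-[3-(benzyloxy)-2,4,5-trimethoxyphenyl]-5-[2,4,6-tris(benzyloxy)phenyl]isoxazole, via nitrile oxide 13 (not isolated)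
Conditions: Et3N (syringe pump, 10 h), toluene (concentrated in 4), 60 °C; 12 in 1.3-fold excess
Reagents that add atoms: none
Why: Et3N removes HCl from 12 to give nitrile oxide 13, which adds across the triple bond of 4 in a concerted, asynchronous [3+2] (Huisgen) cycloaddition, the standard nitrile oxide–terminal alkyne route to 3,5-disubstituted isoxazoles. The five-membered ring closes intermolecularly as two bonds form together, the nitrile oxide carbon to the terminal alkyne CH (future C2–C3) and the nitrile oxide oxygen to the aryl-bearing alkyne carbon (future C4–O), and the product is aromatic as formed, so no oxidation follows. No stereocentre is created. The selectivity needed is regiochemical: the unsubstituted alkyne terminus is the less hindered end and holds the larger HOMO coefficient of this donor-substituted arylacetylene, so it pairs with the electrophilic carbon of 13, and the two ortho benzyloxy groups of 4 make the reverse orientation still less accessible. The competing process, dimerisation of 13 to the furoxan, is second order in 13 and is held back by releasing 13 slowly into a concentrated solution of 4, helped by the ortho methoxy group of 13.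

Step 10
Reactants: 14 3-[3-(benzyloxy)-2,4,5-trimethoxyphenyl]-5-[2,4,6-tris(benzyloxy)phenyl]isoxazole
Product: 15 (Z)-3-amino-3-(3-hydroxy-2,4,5-trimethoxyphenyl)-1-(2,4,6-trihydroxyphenyl)prop-2-en-1-one
Conditions: H2 (4 bar), 10% Pd/C, THF/MeOH, rt
Reagents that add atoms: none
Why: Catalytic hydrogenolysis, in which the weak isoxazole N–O bond is cleaved to a vinylogous amide (Z, held by an N–H···O=C hydrogen bond) that resists further reduction, while the four O-benzyl bonds fall in the same operation and the methyl ethers stay.

Step 11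
Reactants: 15 (Z)-3-amino-3-(3-hydroxy-2,4,5-trimethoxyphenyl)-1-(2,4,6-trihydroxyphenyl)prop-2-en-1-one
Product: 16 5,7,3'-trihydroxy-2',4',5'-trimethoxyflavone
Conditions: conc. HCl, EtOH, reflux
Reagents that add atoms: none
Why: Acid-promoted addition–elimination (cyclocondensation of an o-hydroxyaryl enaminoketone to a 4-pyranone), in which protonation turns C2 into an iminium-type electrophile, either ortho hydroxyl of the symmetric ring A adds with the same result, and nitrogen leaves as ammonium chloride to give the aromatic ring C.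

Compound list
1 | 2,4,6-trihydroxybenzaldehyde | O=Cc1c(O)cc(O)cc1O | starting material
2 | 2,4,6-tris(benzyloxy)benzaldehyde | O=Cc1c(OCc2ccccc2)cc(OCc2ccccc2)cc1OCc1ccccc1 | intermediate
3 | dimethyl (1-diazo-2-oxopropyl)phosphonate | COP(=O)(OC)C(=[N+]=[N-])C(C)=O | starting material
4 | 1,3,5-tris(benzyloxy)-2-ethynylbenzene | C#Cc1c(OCc2ccccc2)cc(OCc2ccccc2)cc1OCc1ccccc1 | intermediate
5 | 2-hydroxy-3,4-dimethoxybenzaldehyde | COc1ccc(C=O)c(O)c1OC | starting material
6 | 2-(benzyloxy)-3,4-dimethoxybenzaldehyde | COc1ccc(C=O)c(OCc2ccccc2)c1OC | intermediate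
7 | 2-(benzyloxy)-3,4-dimethoxyphenyl formate | COc1ccc(OC=O)c(OCc2ccccc2)c1OC | intermediate
8 | 2-(benzyloxy)-3,4-dimethoxyphenol | COc1ccc(O)c(OCc2ccccc2)c1OC | intermediate
9 | 3-(benzyloxy)-2-hydroxy-4,5-dimethoxybenzaldehyde | COc1cc(C=O)c(O)c(OCc2ccccc2)c1OC | intermediate
10 | 3-(benzyloxy)-2,4,5-trimethoxybenzaldehyde | COc1cc(C=O)c(OC)c(OCc2ccccc2)c1OC | intermediate
11 | (E)-3-(benzyloxy)-2,4,5-trimethoxybenzaldehyde oxime | COc1cc(/C=N/O)c(OC)c(OCc2ccccc2)c1OC | intermediate
12 | (Z)-3-(benzyloxy)-N-hydroxy-2,4,5-trimethoxybenzenecarboximidoyl chloride | COc1cc(/C(Cl)=N/O)c(OC)c(OCc2ccccc2)c1OC | intermediate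
13 | 3-(benzyloxy)-2,4,5-trimethoxybenzonitrile oxide | COc1cc(C#[N+][O-])c(OC)c(OCc2ccccc2)c1OC | intermediate
14 | 3-[3-(benzyloxy)-2,4,5-trimethoxyphenyl]-5-[2,4,6-tris(benzyloxy)phenyl]isoxazole | COc1cc(-c2cc(-c3c(OCc4ccccc4)cc(OCc4ccccc4)cc3OCc3ccccc3)on2)c(OC)c(OCc2ccccc2)c1OC | intermediate
15 | (Z)-3-amino-3-(3-hydroxy-2,4,5-trimethoxyphenyl)-1-(2,4,6-trihydroxyphenyl)prop-2-en-1-one | COc1cc(/C(N)=C/C(=O)c2c(O)cc(O)cc2O)c(OC)c(O)c1OC | intermediate
16 | 5,7,3'-trihydroxy-2',4',5'-trimethoxyflavone | COc1cc(-c2cc(=O)c3c(O)cc(O)cc3o2)c(OC)c(O)c1OC | target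

Total step count: 11.
Longest linear sequence: 9 steps (5 to 16, steps 3 to 11). The ring A branch (steps 1 and 2) joins at step 9.

Steps most likely to fail

Step 9. Dimerisation of the nitrile oxide may outrun its addition to an alkyne whose aryl-bearing carbon is screened by two ortho benzyloxy groups. The fallback builds the same isoxazole without a dipole. It sets out from alkyne 4 and aldehyde 10 and comes back at isoxazole 14. Alkyne 4 is deprotonated with n-BuLi (THF, −78 °C) and added to 10, giving the racemic propargylic alcohol 1-[3-(benzyloxy)-2,4,5-trimethoxyphenyl]-3-[2,4,6-tris(benzyloxy)phenyl]prop-2-yn-1-ol F1. MnO2 in CH2Cl2 oxidises this to the ynone 1-[3-(benzyloxy)-2,4,5-trimethoxyphenyl]-3-[2,4,6-tris(benzyloxy)phenyl]prop-2-yn-1-one F2. NH2OH·HCl with pyridine in EtOH should condense at the carbonyl rather than add in a conjugate sense, because the alkyne carbon next to the donor ring A is hindered and electron-rich. This gives the ynone oxime with OH on the alkyne side, (E)-1-[3-(benzyloxy)-2,4,5-trimethoxyphenyl]-3-[2,4,6-tris(benzyloxy)phenyl]prop-2-yn-1-one oxime F3. Catalytic AuCl3 in CH2Cl2 then cycloisomerises F3, by 5-endo-dig attack of the oxime oxygen on the ring A-bearing alkyne carbon, to 14.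

Step 10. Loss of the benzyl groups may run ahead of N–O cleavage in the hindered diaryl isoxazole, so that the reaction stalls on the catalyst. Long exposure could also begin to reduce the enaminone. The fallback separates the two tasks. It sets out from 14 and comes back at 15. Mo(CO)6 in MeCN/H2O at reflux cleaves only the N–O bond and gives the benzyl-protected enaminoketone (Z)-3-amino-3-[3-(benzyloxy)-2,4,5-trimethoxyphenyl]-1-[2,4,6-tris(benzyloxy)phenyl]prop-2-en-1-one F4, which can be purified by chromatography. A short O-debenzylation (H2 1 bar, Pd/C, EtOAc/MeOH) then delivers 15.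

Step 2. The diazophosphonate anion may add only slowly to a carbonyl that is electron-rich and flanked by two ortho substituents, and the reagent may decay in basic methanol before conversion is complete. The fallback is a Corey–Fuchs sequence. It sets out from aldehyde 2 and comes back at alkyne 4. CBr4 and PPh3 in CH2Cl2 at 0 °C give the dibromoalkene 1,3,5-tris(benzyloxy)-2-(2,2-dibromoethenyl)benzene F5. n-BuLi (2.2 equiv, THF, −78 °C) followed by a proton quench converts F5 into 4 by bromine–lithium exchange and Fritsch–Buttenberg–Wiechell rearrangement.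

Further compounds
F1 | step 9 | rac-1-[3-(benzyloxy)-2,4,5-trimethoxyphenyl]-3-[2,4,6-tris(benzyloxy)phenyl]prop-2-yn-1-ol | COc1cc(C(O)C#Cc2c(OCc3ccccc3)cc(OCc3ccccc3)cc2OCc2ccccc2)c(OC)c(OCc2ccccc2)c1OC
F2 | step 9 | 1-[3-(benzyloxy)-2,4,5-trimethoxyphenyl]-3-[2,4,6-tris(benzyloxy)phenyl]prop-2-yn-1-one | COc1cc(C(=O)C#Cc2c(OCc3ccccc3)cc(OCc3ccccc3)cc2OCc2ccccc2)c(OC)c(OCc2ccccc2)c1OC
F3 | step 9 | (E)-1-[3-(benzyloxy)-2,4,5-trimethoxyphenyl]-3-[2,4,6-tris(benzyloxy)phenyl]prop-2-yn-1-one oxime | COc1cc(/C(C#Cc2c(OCc3ccccc3)cc(OCc3ccccc3)cc2OCc2ccccc2)=N/O)c(OC)c(OCc2ccccc2)c1OC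
F4 | step 10 | (Z)-3-amino-3-[3-(benzyloxy)-2,4,5-trimethoxyphenyl]-1-[2,4,6-tris(benzyloxy)phenyl]prop-2-en-1-one | COc1cc(/C(N)=C/C(=O)c2c(OCc3ccccc3)cc(OCc3ccccc3)cc2OCc2ccccc2)c(OC)c(OCc2ccccc2)c1OC
F5 | step 2 | 1,3,5-tris(benzyloxy)-2-(2,2-dibromoethenyl)benzene | BrC(Br)=Cc1c(OCc2ccccc2)cc(OCc2ccccc2)cc1OCc1ccccc1
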